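**Plan**

- Cuts, using target locants (ring C1 = C=O, C2 = C–N, C4 = carbinol, C6 = C–Cl; acyl chain C1′–C8′; ring side chain C1″–C5″): the amide N–C1′ bond; the C4–C1″ bond; C6–Cl together with C5=C6 (back to a 5,6-epoxide and, further, to the arene of 2,5-dimethoxyaniline); C7′=C8′ (Wittig) and C2′=C3′ (Horner–Wadsworth–Emmons).
- Enabling feature: C4′ and C6′ carry syn methyl groups on either side of C5′H2 and each is bounded outward by an sp2 CH (C3′, C7′). The C3′–C7′ segment is therefore meso-2,4-dimethylpentanedial, with its two formyl carbons as C3′ and C7′.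
- Forward order: dialdehyde → C2′=C3′ enoate at one formyl → C7′=C8′ isopropylidene at the other → acid → anilide. The only carbocycle arrives as the aniline ring and is dearomatised to a quinone monoketal, epoxidised (temporary oxirane), alkylated at C4, unmasked, opened with HCl to the 6-chloro dienone, and C5″ is oxidised last.
- Stereochemistry: C4′/C6′ from auxiliary-controlled choice between the enantiotopic formyl groups; E-C2′=C3′ from the phosphonate; C4 from a cinchonidinium-catalysed epoxidation relayed by Grignard addition anti to the oxirane, which is then erased.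

Key step: step 4

Assumption: the 8-phenylmenthyl phosphonate of the appropriate handedness is taken to olefinate the formyl group on the (S)-configured carbon of the dialdehyde, and N-benzylcinchonidinium chloride to give the (1R,6S)-epoxide; both senses are set by the reagent alone, so N-benzylcinchoninium chloride would be used in the same step if the epoxidation proved opposite.

**Route**

Step 1
Reactants: 1 cis-2,4-dimethylglutaric anhydride
Product: 2 meso-2,4-dimethylpentane-1,5-diol
Conditions: LiAlH4, THF, 0 °C → reflux; H2O quench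
Reagents that add atoms: none
Why: Hydride reduction of a cyclic anhydride to the 1,5-diol with LiAlH4 is routine and does not involve the two methyl-bearing carbons, so the cis (meso) relationship is carried over unchanged.

Step 2
Reactants: 2 meso-2,4-dimethylpentane-1,5-diol
Product: 3 meso-2,4-dimethylpentanedial
Conditions: (COCl)2, DMSO, CH2Cl2, −78 °C; then i-Pr2NEt, −78 → −20 °C; cold non-aqueous work-up, used at once
Reagents that add atoms: none
Why: In the Swern oxidation both hydroxyl groups are activated as alkoxysulfonium ions before the base is added, so no lactol or lactone can form, and the hindered amine at low temperature should leave the two epimerisable α-centres untouched.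

Step 3
Reactants: 4 8-phenylmenthol; 5 diethylphosphonoacetic acid
Product: 6 8-phenylmenthyl 2-(diethoxyphosphoryl)acetate
Conditions: N,N′-dicyclohexylcarbodiimide (DCC), 4-(dimethylamino)pyridine (cat.), CH2Cl2, 0 °C → rt
Reagents that add atoms: none
Why: Steglich esterification (carbodiimide activation with acyl-transfer catalysis) is the standard way to load a phosphonoacetic acid onto a hindered secondary alcohol, and the carbinol carbon is not involved, so the auxiliary keeps its configuration.

Step 4
Reactants: 3 meso-2,4-dimethylpentanedial (slight excess); 6 8-phenylmenthyl 2-(diethoxyphosphoryl)acetate (enantiomer chosen for the configuration of 8)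
Product: 8 8-phenylmenthyl (2E,4S,6R)-4,6-dimethyl-7-oxohept-2-enoate, via potassium phosphonate carbanion 7 (not isolated)
Conditions: KN(SiMe3)2, 18-crown-6, THF, −78 °C; then 3, −78 °C; pH 7 buffer quench
Reagents that add atoms: none
Why: KN(SiMe3)2 converts 6 into carbanion 7, which adds to one formyl group of 3; the adduct closes to an oxaphosphetane that collapses by syn elimination of potassium diethyl phosphate to the E enoate, as expected for a stabilised diethyl phosphonoacetate whose adducts equilibrate. The closest known reaction type is the asymmetric Horner–Wadsworth–Emmons desymmetrisation of meso dialdehydes with 8-phenylmenthyl phosphonoacetates under KN(SiMe3)2/18-crown-6. No ring is closed. No new sp3 centre is formed: the two methyl-bearing carbons, mirror images of one another in 3, become C4 (S) and C6 (R) of 8 solely through which formyl group reacts, and that choice is controlled by the auxiliary, whose phenyl ring blocks one face of the carbanion so that only one of the two enantiomeric α-methyl aldehyde termini can be approached on its Felkin–Anh-preferred face. The step needs group selectivity, mono-olefination and E geometry; the first rests on this matched pairing, the second on an excess of 3 at −78 °C and on the remaining formyl group of 8 being the mismatched one, the third on the stabilised diethyl phosphonate, and enoates from the other formyl group are diastereomers of 8 that chromatography can remove.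

Step 5
Reactants: 8 8-phenylmenthyl (2E,4S,6R)-4,6-dimethyl-7-oxohept-2-enoate
Product: 9 8-phenylmenthyl (2E,4S,6R)-4,6,8-trimethylnona-2,7-dienoate
Conditions: i-PrPPh3I, n-BuLi, THF, 0 °C; ylide added to 8 at −78 °C, then → 0 °C
Reagents that add atoms: isopropyltriphenylphosphonium iodide, CC(C)[P+](c1ccccc1)(c1ccccc1)c1ccccc1.[I-]
Why: Wittig olefination with the non-stabilised isopropylidene ylide is fast at the aldehyde at −78 °C, well ahead of conjugate addition to the shielded enoate or enolisation of the α-methyl aldehyde, so C6 should keep its configuration, and the new alkene has no geometry to control.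

Step 6
Reactants: 9 8-phenylmenthyl (2E,4S,6R)-4,6,8-trimethylnona-2,7-dienoate
Product: 10 (2E,4S,6R)-4,6,8-trimethylnona-2,7-dienoic acid
Conditions: KOH, EtOH–H2O, 70 °C; then aq. HCl to pH 3
Reagents that add atoms: potassium hydroxide, [K+].[OH-]
Why: Saponification (acyl-oxygen ester hydrolysis) frees the acid and returns the auxiliary; hydroxide in aqueous ethanol should not deprotonate the γ-carbon C4, and the carboxylate once formed is inert to further base.

Step 7
Reactants: 10 (2E,4S,6R)-4,6,8-trimethylnona-2,7-dienoic acid; 11 2,5-dimethoxyaniline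
Product: 12 (2E,4S,6R)-N-(2,5-dimethoxyphenyl)-4,6,8-trimethylnona-2,7-dienamide
Conditions: DCC, 4-(dimethylamino)pyridine (cat.), CH2Cl2, 0 °C → rt
Reagents that add atoms: none
Why: Carbodiimide-mediated amide coupling of an α,β-unsaturated acid with an electron-rich aniline is standard and touches neither the stereocentres nor the alkene geometry.

Step 8
Reactants: 12 (2E,4S,6R)-N-(2,5-dimethoxyphenyl)-4,6,8-trimethylnona-2,7-dienamide
Product: 13 (2E,4S,6R)-N-(6,6-dimethoxy-3-oxocyclohexa-1,4-dien-1-yl)-4,6,8-trimethylnona-2,7-dienamide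
Conditions: PhI(OAc)2, MeOH, 0 °C → rt; aq. NaHCO3 work-up
Reagents that add atoms: methanol, CO; water, O
Why: Oxidative dearomatisation of 2,5-dimethoxyanilides with the trivalent iodine reagent in methanol is the established route to 3-amido-4,4-dimethoxycyclohexa-2,5-dienones: methanol adds ipso at the methoxy carbon next to nitrogen, where the cation is stabilised by nitrogen and by the para methoxy group, the latter is then lost as methanol to unveil the ketone, and without strong acid the isolated alkene and the unsaturated amide are not attacked.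

Step 9
Reactants: 13 (2E,4S,6R)-N-(6,6-dimethoxy-3-oxocyclohexa-1,4-dien-1-yl)-4,6,8-trimethylnona-2,7-dienamide
Product: 14 (2E,4S,6R)-N-[(1R,6S)-2,2-dimethoxy-5-oxo-7-oxabicyclo[4.1.0]hept-3-en-3-yl]-4,6,8-trimethylnona-2,7-dienamide
Conditions: t-BuOOH, NaOH (aq.), N-benzylcinchonidinium chloride (10 mol %), toluene, rt
Reagents that add atoms: tert-butyl hydroperoxide, CC(C)(C)OO
Why: Weitz–Scheffer nucleophilic epoxidation under chiral phase-transfer catalysis is known for amido quinone monoketals; only the unsubstituted enone double bond is electrophilic enough (the other is a vinylogous amide, deprotonated under the conditions, and the chain alkenes are not Michael acceptors for the peroxide), and the cinchonidinium–peroxide ion pair selects the face, giving the cis-fused (1R,6S) oxirane.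

Step 10
Reactants: 15 5-bromopentan-1-ol
Product: 16 (5-bromopentyloxy)(tert-butyl)dimethylsilane
Conditions: TBSCl, imidazole, DMF, 0 °C → rt
Reagents that add atoms: tert-butyldimethylsilyl chloride, CC(C)(C)[Si](C)(C)Cl
Why: Imidazole-assisted silylation of a primary alcohol is routine and masks the hydroxyl for Grignard formation.

Step 11
Reactants: 14 (2E,4S,6R)-N-[(1R,6S)-2,2-dimethoxy-5-oxo-7-oxabicyclo[4.1.0]hept-3-en-3-yl]-4,6,8-trimethylnona-2,7-dienamide; 16 (5-bromopentyloxy)(tert-butyl)dimethylsilane
Product: 18 (2E,4S,6R)-N-[(1R,5R,6S)-5-{5-[tert-butyl(dimethyl)silyl]oxypentyl}-5-hydroxy-2,2-dimethoxy-7-oxabicyclo[4.1.0]hept-3-en-3-yl]-4,6,8-trimethylnona-2,7-dienamide, via Grignard reagent 17 (not isolated)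
Conditions: Mg, THF, 40 °C (16 → 17, 3 equiv); then 14, THF, −78 → −40 °C; pH 7 phosphate buffer
Reagents that add atoms: none
Why: Grignard 1,2-addition to the ketone of a 5,6-epoxy quinone monoketal takes place anti to the oxirane oxygen, so the oxirane sets the new carbinol centre (5R in 18, hydroxyl syn to the oxirane); the first equivalent of reagent deprotonates the amide N–H, which shields the unsaturated amide, and at low temperature the oxirane and the ketal are not opened.

Step 12
Reactants: 18 (2E,4S,6R)-N-[(1R,5R,6S)-5-{5-[tert-butyl(dimethyl)silyl]oxypentyl}-5-hydroxy-2,2-dimethoxy-7-oxabicyclo[4.1.0]hept-3-en-3-yl]-4,6,8-trimethylnona-2,7-dienamide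
Product: 19 (2E,4S,6R)-N-[(1R,5R,6S)-5-{5-[tert-butyl(dimethyl)silyl]oxypentyl}-5-hydroxy-2-oxo-7-oxabicyclo[4.1.0]hept-3-en-3-yl]-4,6,8-trimethylnona-2,7-dienamide
Conditions: montmorillonite K10 clay (moist), CH2Cl2, rt
Reagents that add atoms: water, O
Why: Acid-catalysed ketal hydrolysis on acidic clay is the mild method used for dimethyl ketals of this epoxyquinol class; ionisation of the ketal to an allylic oxocarbenium ion is far faster than ionisation of the tertiary alcohol or opening of the oxirane, and the silyl ether survives.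

Step 13
Reactants: 19 (2E,4S,6R)-N-[(1R,5R,6S)-5-{5-[tert-butyl(dimethyl)silyl]oxypentyl}-5-hydroxy-2-oxo-7-oxabicyclo[4.1.0]hept-3-en-3-yl]-4,6,8-trimethylnona-2,7-dienamide
Product: 22 (2E,4S,6R)-N-[(3R)-5-chloro-3-hydroxy-3-(5-hydroxypentyl)-6-oxocyclohexa-1,4-dien-1-yl]-4,6,8-trimethylnona-2,7-dienamide, via chlorohydrin 20 (not isolated), via silyl chlorodienone 21 (not isolated)
Conditions: HCl (2 M aq.), THF, 0 °C → rt
Reagents that add atoms: hydrogen chloride, Cl
Why: Hydrochloric acid converts α,β-epoxy ketones into α-chloro enones (the reaction type used to make 4-chloro-Δ4-3-keto steroids): chloride opens the protonated oxirane by SN2 attack at target C6, the carbon α to the ketone and the less hindered one, chlorohydrin 20 loses water by acid-catalysed β-elimination to dienone 21, the same acid cleaves the primary silyl ether, and the C4 carbinol is not ionised because its cation would be cross-conjugated with the carbonyl, so C4 keeps its configuration while the two oxirane centres disappear.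

Step 14
Reactants: 22 (2E,4S,6R)-N-[(3R)-5-chloro-3-hydroxy-3-(5-hydroxypentyl)-6-oxocyclohexa-1,4-dien-1-yl]-4,6,8-trimethylnona-2,7-dienamide
Product: 24 5-[(1R)-3-chloro-1-hydroxy-4-oxo-5-{[(2E,4S,6R)-4,6,8-trimethylnona-2,7-dienoyl]amino}cyclohexa-2,5-dien-1-yl]pentanoic acid, via aldehyde 23 (not isolated)
Conditions: 2,2,6,6-tetramethylpiperidin-1-oxyl (TEMPO, cat.), PhI(OAc)2, MeCN–H2O (1:1), rt
Reagents that add atoms: water, O
Why: Oxoammonium-mediated oxidation (TEMPO with PhI(OAc)2 as terminal oxidant in aqueous acetonitrile) takes a primary alcohol through the aldehyde hydrate to the acid while the tertiary alcohol, the alkenes, the enamide and the chloro enone are inert, and the tertiary hydroxyl cannot interfere because that would need a seven-membered lactol.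

**Compound list**

1 | cis-2,4-dimethylglutaric anhydride (meso) | C[C@H]1C[C@@H](C)C(=O)OC1=O | starting material
2 | meso-2,4-dimethylpentane-1,5-diol | OC[C@H](C)C[C@H](C)CO | intermediate
3 | meso-2,4-dimethylpentanedial | O=C[C@H](C)C[C@H](C)C=O | intermediate
4 | 8-phenylmenthol [5-methyl-2-(2-phenylpropan-2-yl)cyclohexan-1-ol] (one enantiomer, drawn throughout without its configuration) | CC(C)(c1ccccc1)C1CCC(C)CC1O | starting material
5 | diethylphosphonoacetic acid | CCOP(=O)(OCC)CC(=O)O | starting material
6 | 8-phenylmenthyl 2-(diethoxyphosphoryl)acetate | CCOP(=O)(OCC)CC(=O)OC1CC(C)CCC1C(C)(C)c1ccccc1 | intermediate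
7 | potassium carbanion of 6 (not isolated) | CCOP(=O)(OCC)[CH-]C(=O)OC1CC(C)CCC1C(C)(C)c1ccccc1.[K+] | intermediate
8 | 8-phenylmenthyl (2E,4S,6R)-4,6-dimethyl-7-oxohept-2-enoate | O=C[C@H](C)C[C@H](C)/C=C/C(=O)OC1CC(C)CCC1C(C)(C)c1ccccc1 | intermediate
9 | 8-phenylmenthyl (2E,4S,6R)-4,6,8-trimethylnona-2,7-dienoate | CC(C)=C[C@H](C)C[C@H](C)/C=C/C(=O)OC1CC(C)CCC1C(C)(C)c1ccccc1 | intermediate
10 | (2E,4S,6R)-4,6,8-trimethylnona-2,7-dienoic acid | CC(C)=C[C@H](C)C[C@H](C)/C=C/C(=O)O | intermediate
11 | 2,5-dimethoxyaniline | COc1ccc(OC)c(N)c1 | starting material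
12 | (2E,4S,6R)-N-(2,5-dimethoxyphenyl)-4,6,8-trimethylnona-2,7-dienamide | CC(C)=C[C@H](C)C[C@H](C)/C=C/C(=O)Nc1cc(OC)ccc1OC | intermediate
13 | (2E,4S,6R)-N-(6,6-dimethoxy-3-oxocyclohexa-1,4-dien-1-yl)-4,6,8-trimethylnona-2,7-dienamide | CC(C)=C[C@H](C)C[C@H](C)/C=C/C(=O)NC1=CC(=O)C=CC1(OC)OC | intermediate
14 | (2E,4S,6R)-N-[(1R,6S)-2,2-dimethoxy-5-oxo-7-oxabicyclo[4.1.0]hept-3-en-3-yl]-4,6,8-trimethylnona-2,7-dienamide | CC(C)=C[C@H](C)C[C@H](C)/C=C/C(=O)NC1=CC(=O)[C@H]2O[C@H]2C1(OC)OC | intermediate
15 | 5-bromopentan-1-ol | OCCCCCBr | starting material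
16 | (5-bromopentyloxy)(tert-butyl)dimethylsilane | CC(C)(C)[Si](C)(C)OCCCCCBr | intermediate
17 | {5-[tert-butyl(dimethyl)silyl]oxypentyl}magnesium bromide (not isolated) | CC(C)(C)[Si](C)(C)OCCCCC[Mg]Br | intermediate
18 | (2E,4S,6R)-N-[(1R,5R,6S)-5-{5-[tert-butyl(dimethyl)silyl]oxypentyl}-5-hydroxy-2,2-dimethoxy-7-oxabicyclo[4.1.0]hept-3-en-3-yl]-4,6,8-trimethylnona-2,7-dienamide | CC(C)=C[C@H](C)C[C@H](C)/C=C/C(=O)NC1=C[C@](O)(CCCCCO[Si](C)(C)C(C)(C)C)[C@H]2O[C@H]2C1(OC)OC | intermediate
19 | (2E,4S,6R)-N-[(1R,5R,6S)-5-{5-[tert-butyl(dimethyl)silyl]oxypentyl}-5-hydroxy-2-oxo-7-oxabicyclo[4.1.0]hept-3-en-3-yl]-4,6,8-trimethylnona-2,7-dienamide | CC(C)=C[C@H](C)C[C@H](C)/C=C/C(=O)NC1=C[C@](O)(CCCCCO[Si](C)(C)C(C)(C)C)[C@H]2O[C@H]2C1=O | intermediate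
20 | (2E,4S,6R)-N-[(3R,4R,5S)-3-{5-[tert-butyl(dimethyl)silyl]oxypentyl}-5-chloro-3,4-dihydroxy-6-oxocyclohex-1-en-1-yl]-4,6,8-trimethylnona-2,7-dienamide (not isolated) | CC(C)=C[C@H](C)C[C@H](C)/C=C/C(=O)NC1=C[C@](O)(CCCCCO[Si](C)(C)C(C)(C)C)[C@@H](O)[C@H](Cl)C1=O | intermediate
21 | (2E,4S,6R)-N-[(3R)-3-{5-[tert-butyl(dimethyl)silyl]oxypentyl}-5-chloro-3-hydroxy-6-oxocyclohexa-1,4-dien-1-yl]-4,6,8-trimethylnona-2,7-dienamide (not isolated) | CC(C)=C[C@H](C)C[C@H](C)/C=C/C(=O)NC1=C[C@](O)(CCCCCO[Si](C)(C)C(C)(C)C)C=C(Cl)C1=O | intermediate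
22 | (2E,4S,6R)-N-[(3R)-5-chloro-3-hydroxy-3-(5-hydroxypentyl)-6-oxocyclohexa-1,4-dien-1-yl]-4,6,8-trimethylnona-2,7-dienamide | CC(C)=C[C@H](C)C[C@H](C)/C=C/C(=O)NC1=C[C@](O)(CCCCCO)C=C(Cl)C1=O | intermediate
23 | (2E,4S,6R)-N-[(3R)-5-chloro-3-hydroxy-6-oxo-3-(5-oxopentyl)cyclohexa-1,4-dien-1-yl]-4,6,8-trimethylnona-2,7-dienamide (not isolated) | CC(C)=C[C@H](C)C[C@H](C)/C=C/C(=O)NC1=C[C@](O)(CCCCC=O)C=C(Cl)C1=O | intermediate
24 | 5-[(1R)-3-chloro-1-hydroxy-4-oxo-5-{[(2E,4S,6R)-4,6,8-trimethylnona-2,7-dienoyl]amino}cyclohexa-2,5-dien-1-yl]pentanoic acid | CC(C)=C[C@H](C)C[C@H](C)/C=C/C(=O)NC1=C[C@](O)(CCCCC(=O)O)C=C(Cl)C1=O | target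

**Step count and risks**

Total steps: 14. Longest linear sequence: 12 steps (steps 1, 2, 4–9 and 11–14, from anhydride 1).

Steps most likely to fail:

1. Step 4. The two enantiotopic formyl groups may be discriminated too weakly, both ends may be olefinated, or the dialdehyde may epimerise before it reacts. Fallback, setting out from diol 2 and returning at aldehyde 8: the enantiotopic ends are told apart at the diol stage by an enzyme instead of at the dialdehyde stage by the phosphonate. A lipase (chosen by screening) with vinyl acetate should acetylate one hydroxymethyl group of 2 to give (2R,4S)-5-hydroxy-2,4-dimethylpentyl acetate F1. Swern oxidation should then give (2R,4S)-2,4-dimethyl-5-oxopentyl acetate F2. Olefination of F2 with phosphonate 6 (LiCl, DBU, MeCN), now needed only for E selectivity, should give 8-phenylmenthyl (2E,4S,6R)-7-acetoxy-4,6-dimethylhept-2-enoate F3. K2CO3 in MeOH should remove the acetate without touching the hindered ester, giving 8-phenylmenthyl (2E,4S,6R)-7-hydroxy-4,6-dimethylhept-2-enoate F4, and Dess–Martin periodinane should oxidise F4 to 8.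

2. Step 9. Facial selectivity in the phase-transfer epoxidation may be poor, and it cannot be upgraded because the chain stereocentres make the two epoxides hard-to-separate diastereomers; the base may also degrade the monoketal. Fallback, setting out from aniline 11 (with acid 10) and returning at epoxide 14: the epoxidation is run on a chain-free carbamate, whose two epoxides are enantiomers and can be enriched by recrystallisation, and the acyl chain is transferred afterwards. Boc2O should convert 11 into tert-butyl N-(2,5-dimethoxyphenyl)carbamate F5. PhI(OAc)2 in MeOH should give tert-butyl N-(6,6-dimethoxy-3-oxocyclohexa-1,4-dien-1-yl)carbamate F6. The same epoxidation conditions should give tert-butyl N-[(1R,6S)-2,2-dimethoxy-5-oxo-7-oxabicyclo[4.1.0]hept-3-en-3-yl]carbamate F7, which is recrystallised. Acid 10 is converted with (COCl)2 and catalytic DMF into (2E,4S,6R)-4,6,8-trimethylnona-2,7-dienoyl chloride F8, which should acylate the lithium salt of F7 (LiOt-Bu, THF) to tert-butyl N-[(1R,6S)-2,2-dimethoxy-5-oxo-7-oxabicyclo[4.1.0]hept-3-en-3-yl]-N-[(2E,4S,6R)-4,6,8-trimethylnona-2,7-dienoyl]carbamate F9. Mg(ClO4)2 in MeCN should then remove the Boc group selectively from the imide nitrogen to give 14.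

3. Step 13. Chloride may open the oxirane at C5 instead of C6 (leading after elimination to a diosphenol), or the acid may ionise the quinol before dehydration is complete. Fallback, setting out from epoxy ketone 19 and returning at diol 22: the one-pot protic cascade is replaced by a directed opening and a separate elimination. Ti(Oi-Pr)4 with diethylammonium chloride, the known C3-selective opening of 2,3-epoxy alcohols by titanium-alkoxide delivery, should place chloride at C6 under direction of the tertiary hydroxyl and give chlorohydrin 20, now isolated. MsCl and Et3N should sulfonylate only the secondary hydroxyl to the mesylate (2E,4S,6R)-N-[(3R,4R,5S)-3-{5-[tert-butyl(dimethyl)silyl]oxypentyl}-5-chloro-3-hydroxy-4-(methanesulfonyloxy)-6-oxocyclohex-1-en-1-yl]-4,6,8-trimethylnona-2,7-dienamide F10, which should eliminate in the same flask (E1cB) to silyl chlorodienone 21. HF·pyridine in THF should then free the primary alcohol to give 22.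

**Further compounds**

F1 | step 4 | (2R,4S)-5-hydroxy-2,4-dimethylpentyl acetate | CC(=O)OC[C@H](C)C[C@H](C)CO
F2 | step 4 | (2R,4S)-2,4-dimethyl-5-oxopentyl acetate | CC(=O)OC[C@H](C)C[C@H](C)C=O
F3 | step 4 | 8-phenylmenthyl (2E,4S,6R)-7-acetoxy-4,6-dimethylhept-2-enoate | CC(=O)OC[C@H](C)C[C@H](C)/C=C/C(=O)OC1CC(C)CCC1C(C)(C)c1ccccc1
F4 | step 4 | 8-phenylmenthyl (2E,4S,6R)-7-hydroxy-4,6-dimethylhept-2-enoate | OC[C@H](C)C[C@H](C)/C=C/C(=O)OC1CC(C)CCC1C(C)(C)c1ccccc1
F5 | step 9 | tert-butyl N-(2,5-dimethoxyphenyl)carbamate | COc1ccc(OC)c(NC(=O)OC(C)(C)C)c1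
F6 | step 9 | tert-butyl N-(6,6-dimethoxy-3-oxocyclohexa-1,4-dien-1-yl)carbamate | CC(C)(C)OC(=O)NC1=CC(=O)C=CC1(OC)OC
F7 | step 9 | tert-butyl N-[(1R,6S)-2,2-dimethoxy-5-oxo-7-oxabicyclo[4.1.0]hept-3-en-3-yl]carbamate | CC(C)(C)OC(=O)NC1=CC(=O)[C@H]2O[C@H]2C1(OC)OC
F8 | step 9 | (2E,4S,6R)-4,6,8-trimethylnona-2,7-dienoyl chloride | CC(C)=C[C@H](C)C[C@H](C)/C=C/C(Cl)=O
F9 | step 9 | tert-butyl N-[(1R,6S)-2,2-dimethoxy-5-oxo-7-oxabicyclo[4.1.0]hept-3-en-3-yl]-N-[(2E,4S,6R)-4,6,8-trimethylnona-2,7-dienoyl]carbamate | CC(C)=C[C@H](C)C[C@H](C)/C=C/C(=O)N(C(=O)OC(C)(C)C)C1=CC(=O)[C@H]2O[C@H]2C1(OC)OC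
F10 | step 13 | (2E,4S,6R)-N-[(3R,4R,5S)-3-{5-[tert-butyl(dimethyl)silyl]oxypentyl}-5-chloro-3-hydroxy-4-(methanesulfonyloxy)-6-oxocyclohex-1-en-1-yl]-4,6,8-trimethylnona-2,7-dienamide | CC(C)=C[C@H](C)C[C@H](C)/C=C/C(=O)NC1=C[C@](O)(CCCCCO[Si](C)(C)C(C)(C)C)[C@@H](OS(C)(=O)=O)[C@H](Cl)C1=O
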